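**Retrosynthetic overview**
1. Numbering (cembrane): C1/C14 are the fusion carbons of the butyrolactone (C15=C17H2, C16=O). C3–C4 is the oxirane (CH3 on C4), C7 is CHOAc next to C8(=C19H2), C12 is CHCH3, C13 is CHOAc. C1–C14 form the 14-membered carbocycle.
2. End game at another oxidation level: the oxirane comes from the E-C3=C4 alkene (Shi epoxidation, last step) and the C7 acetate from a C7 ketone (CBS reduction).
3. Key cut C4–C5. Enabling feature: the oxygenated ring carbon C7 lies three bonds from the methyl-bearing oxirane carbon C4 (C4–C5–C6–C7) and is flanked by the exocyclic C8=C19 methylene. The bridge C5–C6–C7(=O) is therefore what a Heck alkenylation of a vinyl carbinol leaves: E-alkenyl iodide at C4 plus CH2=CH–CH(OH) at C5–C7, closing the ring with internal redox.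
4. The seco compound comes from an indium Barbier union at C1–C14 of bromide 7 (fragment A) with α-hydroxy aldehyde 25, which sets C14 and C1 and gives the cis-α-methylene lactone. Aldehyde 25 derives from (S)-citronellal (C12), a proline aminoxylation (C13) and a Negishi coupling at C8–C9 with bromodiene 13 (fragment B).
5. Ring order: butyrolactone (step 15), then 14-membered carbocycle (step 18), then oxirane (step 21).

Key step: step 18

Remark: C7 is carried as an epimer mixture (undefined in the SMILES of 12, 13 and 20–30) because step 18 erases this centre. Compound 6 is racemic and loses its centre in step 4.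

**Fragment A**

Step 1
Reactants: 1 pent-3-yn-1-ol
Product: 3 (3E)-4-iodopent-3-en-1-ol, via alkenylzirconocene 2 (not isolated)
Conditions: Cp2Zr(H)Cl (2.2 equiv), THF, rt → 40 °C; I2, 0 °C; aq. work-up
Reagents that add atoms: iodine, II
Why: Hydrozirconation is a syn addition, excess Cp2Zr(H)Cl equilibrates the metal to the less hindered methyl-bearing alkyne carbon, and iodinolysis with retention gives the E-2-iodoalkene that fixes the later C3=C4 geometry.

Step 2
Reactants: 3 (3E)-4-iodopent-3-en-1-ol
Product: 4 (3E)-4-iodopent-3-enal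
Conditions: Dess–Martin periodinane, CH2Cl2, 0 °C → rt
Reagents that add atoms: none
Why: Dess–Martin oxidation is mild enough to deliver the β,γ-unsaturated aldehyde without moving the alkene into conjugation.

Step 3
Reactants: 4 (3E)-4-iodopent-3-enal; 5 methyl acrylate
Product: 6 methyl (5E)-3-hydroxy-6-iodo-2-methylidenehept-5-enoate (racemic)
Conditions: DABCO (0.5 equiv), 1,4-dioxane/H2O (1:1), rt
Reagents that add atoms: none
Why: Morita–Baylis–Hillman reaction in which the amine-derived acrylate enolate adds to the unhindered aldehyde, and the new carbinol centre needs no control because step 4 removes it.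

Step 4
Reactants: 6 methyl (5E)-3-hydroxy-6-iodo-2-methylidenehept-5-enoate
Product: 7 methyl (2Z,5E)-2-(bromomethyl)-6-iodohepta-2,5-dienoate
Conditions: PBr3 (0.4 equiv), Et2O, 0 °C
Reagents that add atoms: phosphorus tribromide, BrP(Br)Br
Why: Bromination of a Baylis–Hillman alcohol with allylic transposition (SN2′) gives the primary bromide, Z-configured because allylic strain keeps the C2 chain away from the ester.

**Fragment B**

Step 5
Reactants: 8 acrolein
Product: 10 2-bromoprop-2-enal, via 2,3-dibromopropanal 9 (not isolated)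
Conditions: Br2, CH2Cl2, −78 → 0 °C; Et3N, 0 °C
Reagents that add atoms: bromine, BrBr
Why: Bromine addition followed by base-induced loss of HBr through the acidic α-hydrogen is the standard bromination–dehydrobromination of an enal.

Step 6
Reactants: 10 2-bromoprop-2-enal; 11 vinylmagnesium bromide
Product: 12 2-bromopenta-1,4-dien-3-ol (racemic)
Conditions: THF, −78 °C; aq. work-up
Reagents that add atoms: none
Why: 1,2-Grignard addition of the hard vinyl nucleophile to the aldehyde, and the carbinol (later C7) may be racemic because it is erased in step 18.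

Step 7
Reactants: 12 2-bromopenta-1,4-dien-3-ol
Product: 13 [(2-bromopenta-1,4-dien-3-yl)oxy](tert-butyl)dimethylsilane (racemic)
Conditions: TBSCl, imidazole, DMF, rt
Reagents that add atoms: tert-butyldimethylsilyl chloride, C[Si](C)(Cl)C(C)(C)C
Why: Imidazole-promoted silylation masks the acid- and oxidation-sensitive bis-allylic alcohol for steps 11–16.

**Main line**

Step 8
Reactants: 14 (S)-citronellal
Product: 15 (6S)-8,8-dimethoxy-2,6-dimethyloct-2-ene
Conditions: HC(OMe)3, TsOH·H2O (cat.), MeOH, rt
Reagents that add atoms: trimethyl orthoformate, COC(OC)OC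
Why: Acid-catalysed acetalisation protects the aldehyde (C14) and leaves the chiral-pool C12 methyl centre untouched.

Step 9
Reactants: 15 (6S)-8,8-dimethoxy-2,6-dimethyloct-2-ene
Product: 17 (4S)-6,6-dimethoxy-4-methylhexan-1-ol, via aldehyde 16 (not isolated)
Conditions: O3, CH2Cl2/MeOH, −78 °C; NaBH4, −78 °C → rt
Reagents that add atoms: ozone, [O-][O+]=O
Why: Ozonolysis with reductive work-up cleaves the only alkene and gives the C9 alcohol.

Step 10
Reactants: 17 (4S)-6,6-dimethoxy-4-methylhexan-1-ol
Product: 18 (3S)-6-iodo-1,1-dimethoxy-3-methylhexane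
Conditions: I2, PPh3, imidazole, CH2Cl2, 0 °C
Reagents that add atoms: iodine, II
Why: Appel iodination of a primary alcohol, buffered by imidazole so that the acetal survives.

Step 11
Reactants: 18 (3S)-6-iodo-1,1-dimethoxy-3-methylhexane; 13 [(2-bromopenta-1,4-dien-3-yl)oxy](tert-butyl)dimethylsilane
Product: 20 tert-butyl{[(8S)-10,10-dimethoxy-8-methyl-4-methylidenedec-1-en-3-yl]oxy}dimethylsilane, via alkylzinc iodide 19 (not isolated)
Conditions: Zn dust (cat. BrCH2CH2Br, Me3SiCl), DMA, 40 °C; then 13, Pd(dppf)Cl2 (5 mol %), THF, 40 °C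
Reagents that add atoms: none
Why: Negishi coupling of a primary alkylzinc iodide with a 2-bromo-1-alkene forms C8–C9 and installs the exocyclic methylene together with the vinyl carbinol unit.

Step 12
Reactants: 20 tert-butyl{[(8S)-10,10-dimethoxy-8-methyl-4-methylidenedec-1-en-3-yl]oxy}dimethylsilane
Product: 21 (3S)-8-[(tert-butyldimethylsilyl)oxy]-3-methyl-7-methylidenedec-9-enal
Conditions: PPTS (cat.), acetone/H2O, 45 °C
Reagents that add atoms: water, O
Why: Mild acetal hydrolysis frees the aldehyde under conditions that a secondary TBS ether tolerates.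

Step 13
Reactants: 21 (3S)-8-[(tert-butyldimethylsilyl)oxy]-3-methyl-7-methylidenedec-9-enal
Product: 24 (2R,3S)-8-[(tert-butyldimethylsilyl)oxy]-3-methyl-7-methylidenedec-9-ene-1,2-diol, via aminoxy aldehyde 22 (not isolated), via aminoxy alcohol 23 (not isolated)
Conditions: PhNO, L-proline (20 mol %), DMSO, rt; MeOH, NaBH4, 0 °C; AcOH, Zn dust, rt
Reagents that add atoms: nitrosobenzene, O=Nc1ccccc1
Why: Proline-catalysed α-aminoxylation in which the enamine of 21 attacks the oxygen of nitrosobenzene held by the carboxylic acid of L-proline, so C13 is set as R under catalyst control, and hydride reduction followed by N–O cleavage gives the diol.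

Step 14
Reactants: 24 (2R,3S)-8-[(tert-butyldimethylsilyl)oxy]-3-methyl-7-methylidenedec-9-ene-1,2-diol
Product: 25 (2R,3S)-8-[(tert-butyldimethylsilyl)oxy]-2-hydroxy-3-methyl-7-methylidenedec-9-enal
Conditions: TEMPO (10 mol %), N-chlorosuccinimide, Bu4NCl (cat.), CH2Cl2/aq. NaHCO3, 0 °C; used crude
Reagents that add atoms: none
Why: Oxoammonium (TEMPO) oxidation is sterically selective for the primary alcohol of the diol and avoids the glycol cleavage that hypervalent iodine co-oxidants could cause.

Step 15
Reactants: 25 (2R,3S)-8-[(tert-butyldimethylsilyl)oxy]-2-hydroxy-3-methyl-7-methylidenedec-9-enal; 7 methyl (2Z,5E)-2-(bromomethyl)-6-iodohepta-2,5-dienoate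
Product: 28 (4S,5R)-5-[(1R,2S)-7-(tert-butyldimethylsilyloxy)-1-hydroxy-2-methyl-6-methylidenenon-8-en-1-yl]-4-[(2E)-3-iodobut-2-en-1-yl]-3-methylideneoxolan-2-one, via allylindium dibromide 26 (not isolated), via hydroxy ester 27 (not isolated)
Conditions: In powder, THF/H2O (1:1), rt; then TsOH·H2O (cat.), CH2Cl2, rt
Reagents that add atoms: none
Why: Barbier-type allylindium addition in water in which trivalent indium chelates the free C13 hydroxyl and the aldehyde oxygen (C13/C14 syn), the chair transition state of the Z-configured allyl unit places the C2 chain syn to the new C14 oxygen (C14 R, C1 S), and acid then closes the cis-α-methylene-γ-butyrolactone through the C14 hydroxyl rather than the six-membered alternative.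

Step 16
Reactants: 28 lactone alcohol
Product: 29 (1R,2S)-7-(tert-butyldimethylsilyloxy)-1-{(2R,3S)-3-[(2E)-3-iodobut-2-en-1-yl]-4-methylidene-5-oxooxolan-2-yl}-2-methyl-6-methylidenenon-8-en-1-yl acetate
Conditions: Ac2O, pyridine, DMAP (cat.), CH2Cl2, 0 °C → rt
Reagents that add atoms: acetic anhydride, CC(=O)OC(C)=O
Why: DMAP-catalysed acetylation installs the C13 acetate of the target early and removes a hydroxyl that could add to the methylene lactone or be oxidised by palladium in step 18.

Step 17
Reactants: 29 silyl ether acetate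
Product: 30 (1R,2S)-7-hydroxy-1-{(2R,3S)-3-[(2E)-3-iodobut-2-en-1-yl]-4-methylidene-5-oxooxolan-2-yl}-2-methyl-6-methylidenenon-8-en-1-yl acetate (C7 epimers)
Conditions: HF·pyridine, pyridine/THF, 0 °C → rt
Reagents that add atoms: none
Why: Buffered fluoride desilylation frees the bis-allylic alcohol without basic fluoride, which would attack the methylene lactone.

Step 18
Reactants: 30 seco iodo alcohol
Product: 32 (1S,3E,12S,13R,14R)-13-acetoxy-7-oxocembra-3,8(19),15(17)-trien-16,14-olide, via enol 31 (not isolated)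
Conditions: Pd(OAc)2 (20 mol %), Bu4NCl (2 equiv), NaHCO3 (5 equiv), DMF, 2 mM (slow addition of 30), 60 °C
Reagents that add atoms: none
Why: Proposed new method: zerovalent palladium inserts into the C4–I bond, the E-alkenylpalladium adds across the monosubstituted C5=C6 alkene with C4–C5 bond formation at the CH2 terminus, and syn β-hydride elimination of the carbinol hydrogen at C7 releases enol 31, which tautomerises to ketone 32, so the C7 alcohol pays for the saturated C5–C6 bridge in a redox-neutral way. The closest known reaction types are the intermolecular Mizoroki–Heck alkenylation of secondary allylic alcohols to γ,δ-unsaturated ketones, the redox-relay Heck reaction of alkenols and the macrocyclic Heck reaction, and their combination in a 14-membered closure on a bis-allylic alcohol is the untested part. The carbocycle closes in the 14-endo-trig mode, which macrocyclic Heck reactions normally follow because the metal-bound carbon goes to the unhindered alkene terminus. No stereocentre is created: the E geometry of C3=C4 is carried over from 30 with retention and the undefined C7 centre is erased, so both C7 epimers converge on 32. The step needs chemoselectivity for C5=C6 over the 1,1-disubstituted C8=C19 and C15=C17 alkenes, which the faster insertion of monosubstituted alkenes secures, and the trans relation of palladium and C2 on the alkenyl unit forbids any five- or six-membered closure onto the methylene lactone. It also needs elimination towards C7–H rather than C5–H, which halide-rich, silver-free conditions and the hydridic carbinol C–H favour, while any dienol formed can re-enter by hydropalladation.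

Step 19
Reactants: 32 macrocyclic enone
Product: 33 (1S,3E,7R,12S,13R,14R)-13-acetoxy-7-hydroxycembra-3,8(19),15(17)-trien-16,14-olide
Conditions: (S)-2-methyl-CBS-oxazaborolidine (30 mol %), catecholborane, toluene, −78 °C; aq. work-up
Reagents that add atoms: none
Why: Corey–Bakshi–Shibata reduction in which the ketone binds the (S)-oxazaborolidine–borane complex with the branched alkenyl arm C8 as the large group and C6H2 as the small group, so hydride reaches the face that gives the 7R alcohol, and 1,2-reduction at −78 °C spares lactone, acetate and alkenes.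

Step 20
Reactants: 33 7R alcohol
Product: 34 (1S,3E,7R,12S,13R,14R)-7,13-diacetoxycembra-3,8(19),15(17)-trien-16,14-olide
Conditions: Ac2O, pyridine, DMAP (cat.), CH2Cl2, 0 °C → rt
Reagents that add atoms: acetic anhydride, CC(=O)OC(C)=O
Why: Acetylation with retention at C7 also blocks the hydroxyl that could otherwise open the coming oxirane at C4 to give a tetrahydrofuran.

Step 21
Reactants: 34 diacetate
Product: 35 (1S,3R,4R,7R,12S,13R,14R)-7,13-diacetoxy-3,4-epoxycembra-8(19),15(17)-dien-16,14-olide (target)
Conditions: D-fructose-derived Shi ketone (30 mol %), KHSO5 (as 2KHSO5·KHSO4·K2SO4), K2CO3, Bu4NHSO4 (cat.), MeCN/CH2(OMe)2/aq. Na2B4O7 buffer, 0 °C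
Reagents that add atoms: potassium peroxymonosulfate, [K+].[O-]S(=O)(=O)OO
Why: Shi epoxidation in which the electrophilic dioxirane picks the only electron-rich trisubstituted alkene over the acetate-deactivated C8=C19 and the acrylate C15=C17, and the spiro transition state of the D-fructose-derived catalyst delivers oxygen to the face of the E-alkene that gives the (3R,4R)-oxirane with C2 and C5 trans.

**Compound list**
1 | pent-3-yn-1-ol | CC#CCCO | starting material
2 | (E)-alkenylzirconocene chloride of 1 (Zr on the methyl-bearing carbon, O-zirconated) | C/C(=C\CCO[Zr](Cl)(C1C=CC=C1)C1C=CC=C1)[Zr](Cl)(C1C=CC=C1)C1C=CC=C1 | intermediate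
3 | (3E)-4-iodopent-3-en-1-ol | OCC/C=C(\C)I | intermediate
4 | (3E)-4-iodopent-3-enal | O=CC/C=C(\C)I | intermediate
5 | methyl acrylate | C=CC(=O)OC | starting material
6 | methyl (5E)-3-hydroxy-6-iodo-2-methylidenehept-5-enoate (racemic) | C=C(C(=O)OC)C(O)C/C=C(\C)I | intermediate
7 | methyl (2Z,5E)-2-(bromomethyl)-6-iodohepta-2,5-dienoate | COC(=O)/C(CBr)=C/C/C=C(\C)I | intermediate
8 | acrolein | C=CC=O | starting material
9 | 2,3-dibromopropanal | O=CC(Br)CBr | intermediate
10 | 2-bromoprop-2-enal | C=C(Br)C=O | intermediate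
11 | vinylmagnesium bromide | C=C[Mg]Br | starting material
12 | 2-bromopenta-1,4-dien-3-ol (racemic) | C=CC(O)C(Br)=C | intermediate
13 | [(2-bromopenta-1,4-dien-3-yl)oxy](tert-butyl)dimethylsilane (racemic) | C=CC(O[Si](C)(C)C(C)(C)C)C(Br)=C | intermediate
14 | (S)-citronellal, (3S)-3,7-dimethyloct-6-enal | CC(C)=CCC[C@H](C)CC=O | starting material
15 | (6S)-8,8-dimethoxy-2,6-dimethyloct-2-ene | CC(C)=CCC[C@H](C)CC(OC)OC | intermediate
16 | (4S)-6,6-dimethoxy-4-methylhexanal | O=CCC[C@H](C)CC(OC)OC | intermediate
17 | (4S)-6,6-dimethoxy-4-methylhexan-1-ol | OCCC[C@H](C)CC(OC)OC | intermediate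
18 | (3S)-6-iodo-1,1-dimethoxy-3-methylhexane | ICCC[C@H](C)CC(OC)OC | intermediate
19 | [(4S)-6,6-dimethoxy-4-methylhexyl]zinc iodide | I[Zn]CCC[C@H](C)CC(OC)OC | intermediate
20 | tert-butyl{[(8S)-10,10-dimethoxy-8-methyl-4-methylidenedec-1-en-3-yl]oxy}dimethylsilane (C3 epimers) | C=CC(O[Si](C)(C)C(C)(C)C)C(=C)CCC[C@H](C)CC(OC)OC | intermediate
21 | (3S)-8-[(tert-butyldimethylsilyl)oxy]-3-methyl-7-methylidenedec-9-enal | C=CC(O[Si](C)(C)C(C)(C)C)C(=C)CCC[C@H](C)CC=O | intermediate
22 | (2R,3S)-2-(anilinooxy)-8-[(tert-butyldimethylsilyl)oxy]-3-methyl-7-methylidenedec-9-enal | C=CC(O[Si](C)(C)C(C)(C)C)C(=C)CCC[C@H](C)[C@@H](ONc1ccccc1)C=O | intermediate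
23 | (2R,3S)-2-(anilinooxy)-8-[(tert-butyldimethylsilyl)oxy]-3-methyl-7-methylidenedec-9-en-1-ol | C=CC(O[Si](C)(C)C(C)(C)C)C(=C)CCC[C@H](C)[C@@H](ONc1ccccc1)CO | intermediate
24 | (2R,3S)-8-[(tert-butyldimethylsilyl)oxy]-3-methyl-7-methylidenedec-9-ene-1,2-diol | C=CC(O[Si](C)(C)C(C)(C)C)C(=C)CCC[C@H](C)[C@@H](O)CO | intermediate
25 | (2R,3S)-8-[(tert-butyldimethylsilyl)oxy]-2-hydroxy-3-methyl-7-methylidenedec-9-enal | C=CC(O[Si](C)(C)C(C)(C)C)C(=C)CCC[C@H](C)[C@@H](O)C=O | intermediate
26 | allylindium dibromide derived from 7 (In in place of Br) | COC(=O)/C(C[In](Br)Br)=C/C/C=C(\C)I | intermediate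
27 | methyl (3S,4R,5R,6S)-11-(tert-butyldimethylsilyloxy)-4,5-dihydroxy-3-[(2E)-3-iodobut-2-en-1-yl]-6-methyl-2,10-dimethylidenetridec-12-enoate | C=CC(O[Si](C)(C)C(C)(C)C)C(=C)CCC[C@H](C)[C@@H](O)[C@H](O)[C@@H](C/C=C(\C)I)C(=C)C(=O)OC | intermediate
28 | (4S,5R)-5-[(1R,2S)-7-(tert-butyldimethylsilyloxy)-1-hydroxy-2-methyl-6-methylidenenon-8-en-1-yl]-4-[(2E)-3-iodobut-2-en-1-yl]-3-methylideneoxolan-2-one | C=CC(O[Si](C)(C)C(C)(C)C)C(=C)CCC[C@H](C)[C@@H](O)[C@@H]1OC(=O)C(=C)[C@@H]1C/C=C(\C)I | intermediate
29 | C13 acetate of 28 | C=CC(O[Si](C)(C)C(C)(C)C)C(=C)CCC[C@H](C)[C@@H](OC(C)=O)[C@@H]1OC(=O)C(=C)[C@@H]1C/C=C(\C)I | intermediate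
30 | seco iodo alcohol (29 with free C7 hydroxyl, C7 epimers) | C=CC(O)C(=C)CCC[C@H](C)[C@@H](OC(C)=O)[C@@H]1OC(=O)C(=C)[C@@H]1C/C=C(\C)I | intermediate
31 | macrocyclic C6=C7 enol of 32 | C=C1CCC[C@H](C)[C@@H](OC(C)=O)[C@@H]2OC(=O)C(=C)[C@@H]2C/C=C(\C)CC=C1O | intermediate
32 | (1S,3E,12S,13R,14R)-13-acetoxy-7-oxocembra-3,8(19),15(17)-trien-16,14-olide | C=C1CCC[C@H](C)[C@@H](OC(C)=O)[C@@H]2OC(=O)C(=C)[C@@H]2C/C=C(\C)CCC1=O | intermediate
33 | (1S,3E,7R,12S,13R,14R)-13-acetoxy-7-hydroxycembra-3,8(19),15(17)-trien-16,14-olide | C=C1CCC[C@H](C)[C@@H](OC(C)=O)[C@@H]2OC(=O)C(=C)[C@@H]2C/C=C(\C)CC[C@H]1O | intermediate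
34 | (1S,3E,7R,12S,13R,14R)-7,13-diacetoxycembra-3,8(19),15(17)-trien-16,14-olide | C=C1CCC[C@H](C)[C@@H](OC(C)=O)[C@@H]2OC(=O)C(=C)[C@@H]2C/C=C(\C)CC[C@H]1OC(C)=O | intermediate
35 | (1S,3R,4R,7R,12S,13R,14R)-7,13-diacetoxy-3,4-epoxycembra-8(19),15(17)-dien-16,14-olide | C=C1CCC[C@H](C)[C@@H](OC(C)=O)[C@@H]2OC(=O)C(=C)[C@@H]2C[C@H]2O[C@]2(C)CC[C@H]1OC(C)=O | target

**Totals:** 21 steps. The longest linear sequence is 14 steps (steps 8–21, from (S)-citronellal 14).

**Steps most likely to fail**

1. Step 18 (labelled step).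
   - *What may go wrong:* β-hydride elimination towards C5 giving a conjugated dienol, hydrodehalogenation of the alkenylpalladium, oligomerisation, or palladium hydride-induced migration of the C8=C19 alkene into the ring.
   - *Fallback, from 29 back to 32, all known reaction types:* disiamylborane, which prefers monosubstituted over 1,1-disubstituted and electron-poor alkenes, hydroborates the vinyl group of 29 to the alkyl(disiamyl)borane F1. A B-alkyl Suzuki–Miyaura macrocyclisation (Pd(dppf)Cl2, AsPh3, Cs2CO3, DMF/THF/H2O, high dilution) forms the same C4–C5 bond and gives the macrocyclic silyl ether F2. HF·pyridine frees the macrocyclic allylic alcohol F3 (C7 epimers), and Dess–Martin oxidation converges both epimers on 32.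

2. Step 15.
   - *What may go wrong:* incomplete chelation in water leading to poor facial selectivity at the aldehyde, or epimerisation and ketol shift of crude 25.
   - *Fallback, from 25 back to 29, replacing substrate chelation by catalyst control:* 25 is acetylated (Ac2O, pyridine) to the α-acetoxy aldehyde F4. Bromide 7 is added with nickel-free CrCl2 and a chiral bis(oxazolinyl)carbazole ligand (Nozaki–Hiyama–Kishi-type allylation by an allylchromium species, ligand chosen for the C14 R face) to give the acetoxy hydroxy ester F5. Catalytic TsOH lactonises F5 directly to 29.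

3. Step 21.
   - *What may go wrong:* the macrocycle may expose only one face of C3=C4 and override the catalyst (poor or wrong facial selectivity), and acetate may be lost at the basic pH.
   - *Fallback, from 34 back to 35:* NBS in aqueous THF forms the bromonium ion on the exposed face and water opens it at the tertiary C4 from the opposite face, giving the bromohydrin F6. DBU in CH2Cl2 closes the ring with inversion at C3. The oxirane oxygen therefore ends on the face that direct oxygen transfer cannot reach, with the trans relation of C2 and C5 preserved.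

**Further compounds**
F1 | step 18 | alkyl(disiamyl)borane (29 with CH=CH2 converted into CH2CH2B(CHMeCHMe2)2) | CC(C)C(C)B(CCC(O[Si](C)(C)C(C)(C)C)C(=C)CCC[C@H](C)[C@@H](OC(C)=O)[C@@H]1OC(=O)C(=C)[C@@H]1C/C=C(\C)I)C(C)C(C)C
F2 | step 18 | (1S,3E,12S,13R,14R)-13-acetoxy-7-(tert-butyldimethylsilyloxy)cembra-3,8(19),15(17)-trien-16,14-olide (C7 epimers) | C=C1CCC[C@H](C)[C@@H](OC(C)=O)[C@@H]2OC(=O)C(=C)[C@@H]2C/C=C(\C)CCC1O[Si](C)(C)C(C)(C)C
F3 | step 18 | (1S,3E,12S,13R,14R)-13-acetoxy-7-hydroxycembra-3,8(19),15(17)-trien-16,14-olide (C7 epimers) | C=C1CCC[C@H](C)[C@@H](OC(C)=O)[C@@H]2OC(=O)C(=C)[C@@H]2C/C=C(\C)CCC1O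
F4 | step 15 | (2R,3S)-2-acetoxy-8-[(tert-butyldimethylsilyl)oxy]-3-methyl-7-methylidenedec-9-enal | C=CC(O[Si](C)(C)C(C)(C)C)C(=C)CCC[C@H](C)[C@@H](OC(C)=O)C=O
F5 | step 15 | C13 acetate of hydroxy ester 27 | C=CC(O[Si](C)(C)C(C)(C)C)C(=C)CCC[C@H](C)[C@@H](OC(C)=O)[C@H](O)[C@@H](C/C=C(\C)I)C(=C)C(=O)OC
F6 | step 21 | (3S,4R)-3-bromo-4-hydroxy derivative of 34 (bromohydrin) | C=C1CCC[C@H](C)[C@@H](OC(C)=O)[C@@H]2OC(=O)C(=C)[C@@H]2C[C@H](Br)[C@@](O)(C)CC[C@H]1OC(C)=O
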